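**Remark on the chemistry:** the target has no stereogenic centre, so "single enantiomer" is read as the single (8Z,11Z) isomer. Ring atoms are numbered as in the SMILES (C1 chain, C2 H, C3 OH, C4 H, C5 OH, C6 OAc) and chain atoms C1'–C17'.

## The problem

- The ring is a benzene-1,2,4-triol in which only one oxygen is acylated, and it is the most hindered one: C6–O lies between the chain carbon C1 and the free C5–OH. Direct acylation of the triol would favour C3–O or C5–O.
- The C6 ester is a catechol monoester, so any phenoxide at C5 can take the acetyl group over. If the acetyl is lost, the free triol oxidizes in air to the hydroxyquinone. The end of the synthesis must therefore be free of base and oxidant.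
- The chain carries a skipped (8'Z,11'Z)-diene with a doubly allylic C10'H2. This excludes hydrogenolysis, peracids, halogens, BBr3, radical conditions and strong bases at room temperature, and with them the usual methyl or benzyl ether protection of phenols.
- There is no stereocentre. The two Z olefins are the only stereochemical elements and are better bought than made: C1'–C17' together with ring C1 are the 18 carbons of linoleic acid (1), with the correct geometry.
- If 1 is used this way, the C1–C1' bond already exists. The task becomes growing a benzene ring onto the carboxyl carbon, under neutral conditions, with the acetate already on the right oxygen.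
- The enabling feature is the ring pattern. C6–OAc and C3–OH are para (a hydroquinone monoester), C6 sits between an oxygenated carbon (C5) and the chain carbon (C1), and C2 and C4 are CH. This is the pattern delivered by thermal ring expansion of a 4-acyloxy-3-alkoxy-4-(alk-1-en-2-yl)cyclobut-2-enone: C3–C4–C5–C6 are the four ring carbons of the cyclobutenone and C1–C2 are the alkene.

## Retrosynthesis

**13 ⇒ 12.** The O–isopropyl bond at C5–O is the only bond cut. One O-alkyl group has to be carried because the C5 oxygen arrives as the vinylogous ester oxygen of a squarate. Isopropyl is chosen because it comes with the commercial squarate 4 and can be removed by a Lewis acid at low temperature, without base (which would move the acetyl to C5–O) and without hydrogenation. The forward step must dealkylate one ether and leave the aryl acetate and the diene alone.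

**12 ⇒ 9 (key).** The ring bond C2–C3 is cut and C3–C6 is reconnected, so the arene 12 becomes its valence isomer, the cyclobutenone 9.
- Against cutting C1–C1' or acylating a triol: here the acetate is the ester of a tertiary alcohol and is installed before any phenol exists. The free C3–OH is the cyclobutenone carbonyl and the C5 oxygen is the ether, so the three oxygens are differentiated by construction.
- The precursor has no arene and is assembled in one flask from two small pieces.
- The forward reaction needs no reagent. It asks that the alkenyl group rotate inward on ring opening and that the dienylketene close faster than it is trapped.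

**9 ⇒ 7 + 6.** The C6–C1 bond (carbinol carbon to alkenyl carbon) and the O–acetyl bond are cut. The forward step is 1,2-addition of the alkenyllithium 7 to the semisquarate 6, followed by trapping of the alkoxide 8 with an acetyl donor. The addition must go to the ketone-like carbonyl next to the alkoxy carbon; the other carbonyl of 6 is a vinylogous ester and is less electrophilic.

**7 ⇒ 3 ⇒ 2 ⇒ 1.** The C–Li bond of 7 is traced to the hydrazone 3 (Shapiro reaction), and 3 to the methyl ketone 2. Ketone 2 comes from linoleic acid 1 by cutting the C–CH3 bond. The carboxyl carbon of 1 becomes ring C1 and the added methyl becomes ring C2–H. No olefin has to be made and the diene is never a reacting site.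

**6 ⇒ 4.** One alkoxy group of diisopropyl squarate 4 is exchanged for hydrogen by monoreduction to 5 and acid-induced loss of isopropanol. This is one step from a commercial compound.

## Roads not taken

**Alternative 1:** the obvious cut, C1–C1' (aryl–alkyl).
- Forward key step: sp2–sp3 coupling of a tri-O-protected hydroxyquinol nucleophile with a C17 dienyl electrophile, deprotection to the triol A1, then monoacetylation.
- Why the chosen plan is better: the acetyl would have to go to the most hindered of three phenols in A1, and the neighbouring C5–OH makes the C6 and C5 monoesters interconvertible. A1 oxidizes readily in air. Robust ethers cannot be removed next to the skipped diene, so three labile and partly orthogonal groups would be needed, which costs steps. The chosen route never has more than one free phenol competing and never has to select among them.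

**Alternative 2:** a biomimetic cut of the ring into the linoleoyl starter and three acetate units.
- Forward: Michael–Claisen cyclization, decarboxylation and aromatization to the alkylresorcinol A2. The key step would be oxidative acetoxylation of A2 at the carbon ortho to the chain (phenol oxidation with acetate capture, chemical or anodic).
- Why the chosen plan is better: the product, a hydroquinone monoester with a free para-OH, is easier to oxidize than A2, so over-oxidation to the quinone is built in. The position between the two hydroxyls of A2 competes. The oxidants (Pb(IV), I(III) or an anode) also attack the doubly allylic CH2. Aromatization on the way to A2 needs a further oxidant.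

**Alternative 3:** C-acetyl to O-acetyl transposition, where the C6–O bond is traced back to a C6–C(acetyl) bond.
- Forward: Baeyer–Villiger oxidation of the acetophenone A3 as its bis-silyl ether A4, with aryl migration, then desilylation.
- Why the chosen plan is better: the idea places the acetate regiospecifically, but a peracid cannot be expected to spare two electron-rich Z olefins. A3 needs either a Friedel–Crafts acetylation of A2 (two competing ring positions, Lewis acid) or a longer ring synthesis with oxidative aromatization. Protection and deprotection add two steps. The ring expansion reaches the same differentiation without an oxidant.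

Key step: step 5

## Route

**Step 1**
Reactants: 1 linoleic acid, (9Z,12Z)-octadeca-9,12-dienoic acid
Product: 2 (10Z,13Z)-nonadeca-10,13-dien-2-one
Conditions: MeLi (2.2 equiv), Et2O, 0 °C → rt; inverse quench into cold aq. NH4Cl
Reagents that add atoms: methyllithium, [Li]C
Why: Addition of an alkyllithium to a lithium carboxylate; the dilithio gem-diolate does not collapse before work-up, so the ketone is not exposed to MeLi, and MeLi in ether is too poor a kinetic base to touch the doubly allylic CH2.

**Step 2**
Reactants: 2 (10Z,13Z)-nonadeca-10,13-dien-2-one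
Product: 3 N'-[(2E,10Z,13Z)-nonadeca-10,13-dien-2-ylidene]-2,4,6-triisopropylbenzenesulfonohydrazide
Conditions: TrisNHNH2 (1.05 equiv), MeOH–THF, cat. HCl, rt
Reagents that add atoms: 2,4,6-triisopropylbenzenesulfonyl hydrazide, NNS(=O)(=O)c1c(C(C)C)cc(C(C)C)cc1C(C)C
Why: Condensation of a ketone with a sulfonyl hydrazide; the E isomer (sulfonamide nitrogen syn to the methyl group) should predominate for a methyl alkyl ketone.

**Step 3**
Reactants: 4 diisopropyl squarate, 3,4-diisopropoxycyclobut-3-ene-1,2-dione
Product: 6 3-isopropoxycyclobut-3-ene-1,2-dione, via hydroxycyclobutenone 5 (not isolated)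
Conditions: LiAlH(Ot-Bu)3 (1.05 equiv), THF, −78 → −20 °C; then aq. HCl added to the same flask, 0 °C → rt
Reagents that add atoms: water, O
Why: The hindered hydride adds once to a squarate carbonyl to give 5; acid ionizes the carbinol, water adds at the alkoxy-bearing end of the allyl cation and isopropanol is lost (a 1,3-carbonyl transposition), a known entry to 3-alkoxycyclobutenediones.

**Step 4**
Reactants: 3 N'-[(2E,10Z,13Z)-nonadeca-10,13-dien-2-ylidene]-2,4,6-triisopropylbenzenesulfonohydrazide; 6 3-isopropoxycyclobut-3-ene-1,2-dione
Product: 9 2-isopropoxy-1-[(10Z,13Z)-nonadeca-1,10,13-trien-2-yl]-4-oxocyclobut-2-en-1-yl acetate (racemic), via vinyllithium 7 (not isolated), via lithium alkoxide 8 (not isolated)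
Conditions: 3, n-BuLi (2.05 equiv), THF–hexane, −78 °C, then 0 °C until N2 evolution stops, recool to −78 °C; 6 (0.85 equiv) in THF, −78 °C; Ac2O (3 equiv), −78 → −20 °C
Reagents that add atoms: acetic anhydride, CC(=O)OC(C)=O
Why: Shapiro reaction: the hydrazone dianion (N–H and the syn methyl deprotonated) loses sulfinate and N2 to give the 2-lithio-1-alkene 7. This adds 1,2 to the ketone-like carbonyl of 6 (the other carbonyl is deactivated as a vinylogous ester), and the tertiary lithium alkoxide 8 is O-acetylated in the same flask. The new quaternary carbon forms as a racemate and disappears in step 5.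

**Step 5**
Reactants: 9 2-isopropoxy-1-[(10Z,13Z)-nonadeca-1,10,13-trien-2-yl]-4-oxocyclobut-2-en-1-yl acetate
Product: 12 6-[(8Z,11Z)-heptadeca-8,11-dien-1-yl]-4-hydroxy-2-isopropoxyphenyl acetate, via dienylketene 10 (not isolated), via cyclohexadienone 11 (not isolated)
Conditions: toluene (degassed, ca. 0.01 M), cat. BHT, 110 °C, argon
Reagents that add atoms: none
Why: Thermal conrotatory 4π ring opening of the C(=O)–C(OAc) bond of 9 should give the (3Z)-dienylketene 10. The acetoxy group, a lone-pair donor, is expected to rotate outward and the alkenyl group inward, the usual torquoselectivity of 4-oxygenated cyclobutenones. 10 then closes the six-membered ring by disrotatory 6π electrocyclization between the ketene carbon and the alkene CH2 to give cyclohexa-2,4-dienone 11, which enolizes to phenol 12. The closest known reaction type is the Moore rearrangement of 4-alkenyl-4-hydroxy-, 4-alkoxy- and 4-silyloxycyclobutenones to hydroquinone derivatives. No stereocentre is formed; the racemic quaternary carbon of 9 becomes the sp2 carbon C6. The selectivity needed is constitutional and is fixed by the connectivity of 9: the carbinol oxygen keeps its acetyl and becomes C6–O, the ketone oxygen becomes the free C3–OH, and the isopropoxy carbon becomes C5. The free C3–OH is para to the ester, so no acyl shift can follow. The neutral, reagent-free conditions should leave the skipped diene untouched, and high dilution disfavours bimolecular trapping of the ketene.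

**Step 6**
Reactants: 12 6-[(8Z,11Z)-heptadeca-8,11-dien-1-yl]-4-hydroxy-2-isopropoxyphenyl acetate
Product: 13 ardisiphenol C, 2,4-dihydroxy-6-[(8Z,11Z)-heptadeca-8,11-dien-1-yl]phenyl acetate
Conditions: BCl3 (3 equiv), CH2Cl2, −78 → −20 °C; quench into cold pH 7 buffer; argon, rapid chromatography on acid-washed silica
Reagents that add atoms: none
Why: Lewis acid dealkylation of an aryl isopropyl ether: BCl3 binds the ether oxygen and chloride removes the secondary alkyl group much faster than the aryl ester is attacked. No base is present at any point, so the acetyl group should stay on C6–O.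

## Compound list

1 | linoleic acid, (9Z,12Z)-octadeca-9,12-dienoic acid | CCCCC/C=C\C/C=C\CCCCCCCC(=O)O | starting material
2 | (10Z,13Z)-nonadeca-10,13-dien-2-one | CCCCC/C=C\C/C=C\CCCCCCCC(C)=O | intermediate
3 | N'-[(2E,10Z,13Z)-nonadeca-10,13-dien-2-ylidene]-2,4,6-triisopropylbenzenesulfonohydrazide | CCCCC/C=C\C/C=C\CCCCCCC/C(C)=N/NS(=O)(=O)c1c(C(C)C)cc(C(C)C)cc1C(C)C | intermediate
4 | diisopropyl squarate, 3,4-diisopropoxycyclobut-3-ene-1,2-dione | CC(C)OC1=C(OC(C)C)C(=O)C1=O | starting material
5 | 4-hydroxy-2,3-diisopropoxycyclobut-2-en-1-one (racemic) | CC(C)OC1=C(OC(C)C)C(O)C1=O | intermediate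
6 | 3-isopropoxycyclobut-3-ene-1,2-dione | CC(C)OC1=CC(=O)C1=O | intermediate
7 | [(10Z,13Z)-nonadeca-1,10,13-trien-2-yl]lithium | [Li]C(=C)CCCCCCC/C=C\C/C=C\CCCCC | intermediate
8 | lithium 2-isopropoxy-1-[(10Z,13Z)-nonadeca-1,10,13-trien-2-yl]-4-oxocyclobut-2-en-1-olate (racemic) | CC(C)OC1=CC(=O)C1(O[Li])C(=C)CCCCCCC/C=C\C/C=C\CCCCC | intermediate
9 | 2-isopropoxy-1-[(10Z,13Z)-nonadeca-1,10,13-trien-2-yl]-4-oxocyclobut-2-en-1-yl acetate (racemic) | CC(C)OC1=CC(=O)C1(OC(C)=O)C(=C)CCCCCCC/C=C\C/C=C\CCCCC | intermediate
10 | (3Z)-4-acetoxy-5-[(8Z,11Z)-heptadeca-8,11-dien-1-yl]-3-isopropoxyhexa-1,3,5-trien-1-one (dienylketene) | O=C=C/C(OC(C)C)=C(OC(C)=O)\C(=C)CCCCCCC/C=C\C/C=C\CCCCC | intermediate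
11 | 2-[(8Z,11Z)-heptadeca-8,11-dien-1-yl]-6-isopropoxy-4-oxocyclohexa-1,5-dien-1-yl acetate | O=C1C=C(OC(C)C)C(OC(C)=O)=C(CCCCCCC/C=C\C/C=C\CCCCC)C1 | intermediate
12 | 6-[(8Z,11Z)-heptadeca-8,11-dien-1-yl]-4-hydroxy-2-isopropoxyphenyl acetate | CCCCC/C=C\C/C=C\CCCCCCCc1cc(O)cc(OC(C)C)c1OC(C)=O | intermediate
13 | ardisiphenol C, 2,4-dihydroxy-6-[(8Z,11Z)-heptadeca-8,11-dien-1-yl]phenyl acetate | CCCCC/C=C\C/C=C\CCCCCCCc1cc(O)cc(O)c1OC(C)=O | target

## Step count and least certain steps

Total steps: 6. Longest linear sequence: 5 (steps 1, 2, 4, 5, 6 from linoleic acid). Step 3 is a one-step side branch.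

**Step 5 (key step).** What may go wrong:
- Partial loss of torquoselectivity. Acetoxy is a weaker donor than hydroxy or alkoxy, so some material may open with the alkenyl group outward. That dienylketene cannot close and would be consumed by dimerization or by attack of the ester carbonyl.
- Ionization or 1,3-shift of the tertiary, doubly activated acetate before ring opening.
- Acylation of the product phenol by the ketene if the solution is too concentrated.

Fallback (sets out from 3 and 6, comes back at 12), using the hydroxy version of the ring expansion:
- Vinyllithium 7 is made from 3 as in step 4 and added to 6. The mixture is quenched with aq. NH4Cl instead of anhydride, which should give the carbinol 4-hydroxy-3-isopropoxy-4-[(10Z,13Z)-nonadeca-1,10,13-trien-2-yl]cyclobut-2-en-1-one F1.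
- Heating F1 in degassed toluene should give the hydroquinone 2-[(8Z,11Z)-heptadeca-8,11-dien-1-yl]-6-isopropoxybenzene-1,4-diol F2.
- F2 is acetylated without isolation (Ac2O, pyridine, cat. DMAP) to the diacetate 2-[(8Z,11Z)-heptadeca-8,11-dien-1-yl]-6-isopropoxy-1,4-phenylene diacetate F3.
- In F3 the acetate flanked by two ring hydrogens should be cleaved selectively by pyrrolidine (1 equiv, CH2Cl2, 0 °C), because aminolysis of the di-ortho-substituted ester is much slower. This returns 12.

**Step 4.** What may go wrong:
- Deprotonation of the doubly allylic methylene by n-BuLi or by 7 during the warm-up to 0 °C, which would scramble the Z,Z-diene through a pentadienyl anion.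
- Deprotonation on the methylene side of the hydrazone, giving the internal alkenyllithium.
- Attack of 7 on the vinylogous ester carbonyl of 6, or conjugate addition–elimination at its alkoxy carbon.
- Incomplete acylation of the hindered alkoxide 8.

Fallback (sets out from 2, comes back at 7, which is taken on to 9 as in step 4):
- Kinetic enolization of 2 (LDA, THF, −78 °C) and trapping with PhNTf2 should give the enol triflate (10Z,13Z)-nonadeca-1,10,13-trien-2-yl trifluoromethanesulfonate F4.
- Pd-catalysed stannylation (Me3SnSnMe3, Pd(PPh3)4, LiCl, THF, 60 °C) should give trimethyl[(10Z,13Z)-nonadeca-1,10,13-trien-2-yl]stannane F5.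
- Tin–lithium exchange (MeLi, THF, −78 °C) delivers 7 without excess alkyllithium and without leaving −78 °C.
- If only the acylation fails, the carbinol F1 would be isolated and acetylated with Ac2O/DMAP.

**Step 6.** What may go wrong:
- Addition of HCl to the olefins, or Lewis-acid-induced isomerization of them.
- Migration of the acetyl group from C6–O to the newly freed C5–O during work-up or on silica.
- Solvolytic loss of the acetyl group on quenching.

Fallback (sets out from 3 via 7, comes back at 13), replacing Lewis acid dealkylation by acidolysis of a tert-butyl ether: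
- 3,4-Di-tert-butoxycyclobut-3-ene-1,2-dione F6 (purchased, or made from squaric acid) is converted by the protocol of step 3 into 3-tert-butoxycyclobut-3-ene-1,2-dione F7.
- Addition of 7 and an Ac2O quench should give 2-tert-butoxy-1-[(10Z,13Z)-nonadeca-1,10,13-trien-2-yl]-4-oxocyclobut-2-en-1-yl acetate F8.
- Thermolysis as in step 5 should give 2-tert-butoxy-6-[(8Z,11Z)-heptadeca-8,11-dien-1-yl]-4-hydroxyphenyl acetate F9.
- Brief treatment of F9 with TFA in CH2Cl2 at 0 °C under an argon stream should release 13 with loss of the tert-butyl group as 2-methylpropene.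

## Further compounds

F1 | step 5 | 4-hydroxy-3-isopropoxy-4-[(10Z,13Z)-nonadeca-1,10,13-trien-2-yl]cyclobut-2-en-1-one | CC(C)OC1=CC(=O)C1(O)C(=C)CCCCCCC/C=C\C/C=C\CCCCC
F2 | step 5 | 2-[(8Z,11Z)-heptadeca-8,11-dien-1-yl]-6-isopropoxybenzene-1,4-diol | CCCCC/C=C\C/C=C\CCCCCCCc1cc(O)cc(OC(C)C)c1O
F3 | step 5 | 2-[(8Z,11Z)-heptadeca-8,11-dien-1-yl]-6-isopropoxy-1,4-phenylene diacetate | CCCCC/C=C\C/C=C\CCCCCCCc1cc(OC(C)=O)cc(OC(C)C)c1OC(C)=O
F4 | step 4 | (10Z,13Z)-nonadeca-1,10,13-trien-2-yl trifluoromethanesulfonate | C=C(OS(=O)(=O)C(F)(F)F)CCCCCCC/C=C\C/C=C\CCCCC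
F5 | step 4 | trimethyl[(10Z,13Z)-nonadeca-1,10,13-trien-2-yl]stannane | C=C([Sn](C)(C)C)CCCCCCC/C=C\C/C=C\CCCCC
F6 | step 6 | 3,4-di-tert-butoxycyclobut-3-ene-1,2-dione | CC(C)(C)OC1=C(OC(C)(C)C)C(=O)C1=O
F7 | step 6 | 3-tert-butoxycyclobut-3-ene-1,2-dione | CC(C)(C)OC1=CC(=O)C1=O
F8 | step 6 | 2-tert-butoxy-1-[(10Z,13Z)-nonadeca-1,10,13-trien-2-yl]-4-oxocyclobut-2-en-1-yl acetate | CC(C)(C)OC1=CC(=O)C1(OC(C)=O)C(=C)CCCCCCC/C=C\C/C=C\CCCCC
F9 | step 6 | 2-tert-butoxy-6-[(8Z,11Z)-heptadeca-8,11-dien-1-yl]-4-hydroxyphenyl acetate | CCCCC/C=C\C/C=C\CCCCCCCc1cc(O)cc(OC(C)(C)C)c1OC(C)=O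
A1 | alternative 1 | 6-[(8Z,11Z)-heptadeca-8,11-dien-1-yl]benzene-1,2,4-triol | CCCCC/C=C\C/C=C\CCCCCCCc1cc(O)cc(O)c1O
A2 | alternative 2 | 5-[(8Z,11Z)-heptadeca-8,11-dien-1-yl]benzene-1,3-diol | CCCCC/C=C\C/C=C\CCCCCCCc1cc(O)cc(O)c1
A3 | alternative 3 | 1-{2,4-dihydroxy-6-[(8Z,11Z)-heptadeca-8,11-dien-1-yl]phenyl}ethan-1-one | CCCCC/C=C\C/C=C\CCCCCCCc1cc(O)cc(O)c1C(C)=O
A4 | alternative 3 | 1-{2,4-bis[(tert-butyldimethylsilyl)oxy]-6-[(8Z,11Z)-heptadeca-8,11-dien-1-yl]phenyl}ethan-1-one | CCCCC/C=C\C/C=C\CCCCCCCc1cc(O[Si](C)(C)C(C)(C)C)cc(O[Si](C)(C)C(C)(C)C)c1C(C)=O
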